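The data were computed for an exercise.

188 turnovers per free catalyst is what the flask can book. This turnover allowance is the smaller of c(coupling partner) and c(solid substrate), divided by c(free catalyst). It takes each turnover to consume one coupling partner and one solid substrate and to give one product.

all flasks: free catalyst 32 µM
- zeta: solid substrate 0.010 M; coupling partner 6 mM; the very flask that is asked about, followed so far
- epsilon: solid substrate 0.0050 M; coupling partner 6 mM; run made earlier
- flask: solid substrate 0.010 M; coupling partner 6.00 mM; time 6.0 h

- zeta (time / min: product / %): 8.00: 0; 20.0: 2; 40.0: 12; 60.0: 20; 80.0: 33; 120: 56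
- epsilon (time / h: product / %): 0.333: 8; 0.500: 14; 1.00: 43; 1.50: 72; 2.50: 96; 4.00: 97

(readings scatter by 2 percentage points)

- amount of product in percent of the solid substrate charged, at 80 min, 3.0 h and 6.0 h

- as a solid, counted per litre of solution: solid substrate
- at the start none of the solid substrate is in solution

The ledger reckoned here follows the coupling partner, which at 6.00 mM against 0.010 M of solid substrate is the limiting reagent. Closed at 188 turnovers, the books show 60.0% of the solid substrate as product, so 40.0% of the charge finds no partner. The first entry is the zeta reading at 120 min: 56% of product, or 175 turnovers, with the scatter of a reading. That leaves a balance of 12.5. The readings from 40.0 min to 120 min give a pace of 103 h⁻¹. If that pace holds, the books close near 2.12 h, earlier than the 3.0 h reading. The ledger therefore expects 60.0% at 3.0 h and at 6.0 h, and it takes the 80 min value from the zeta reading of 33%.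

The forecast prints 33%, 59% and 59%, with this ground: “the partner (6 mM) is limiting, so the ceiling is 60% of the solid charged”. Its last two values lie 1 percentage point under the ledger's ceiling.

The flask gives 31.9%, 59.9% and 60.0%, within the tolerance of the forecast.

    starting material + free catalyst → catalyst intermediate A (k = 21.0 L mol⁻¹ s⁻¹)
    coupling partner + catalyst intermediate A → catalyst intermediate B (k = 53.0 L mol⁻¹ s⁻¹)
    catalyst intermediate B ⇌ catalyst intermediate C (K = 1.80, k = 1.30 s⁻¹)
    catalyst intermediate C → free catalyst + product (k = 0.320 s⁻¹)
    solid substrate ⇌ starting material, rate k5*(cs5 - [starting material]) while solid is left; crystals form when [starting material] > cs5 (solubility = 6.30 mM, k = 2.10 × 10⁻⁴ s⁻¹)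

In the flask, the coupling partner stands at 0.123% of its own charge at 3.00 h, and the 60.0% of product at 6.0 h counts 188 turnovers against the allowance of 188. In epsilon, the solid substrate at 0.0050 M stands below the coupling partner at 6 mM, so the allowance is 156 turnovers, or 100% of the solid substrate, and its last reading stands at 97%.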